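**Retrosynthetic overview**
1. Target 9 ⇐ silyl ether 8 ⇐ cis-alcohol 7 ⇐ isoflavone 5: the C3 stereocentre is set last by a reductase-type hydride transfer to the isoflavone (asymmetric transfer hydrogenation with dynamic kinetic resolution); C4 is then re-oxidised and the silyl group removed.
2. 5 ⇐ 4: ring D, the only ring built, is closed late, as in the plant, by cycloetherification of the 4'-OH onto its own 3'-prenyl group; the second ortho-prenylphenol on ring A is held open by silylating its far more acidic 7-OH.
3. 4 ⇐ 3 ⇐ 2: both C-prenyl groups (C8 and C3') arrive together by a double aromatic Claisen rearrangement of the bis(1,1-dimethylallyl) ether.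
4. 2 ⇐ daidzein 1, the biosynthetic precursor, bought with rings A, B and C in place.
5. Ring order: A, B, C from 1; ring D in step 4; stereocentre in step 5.

Assumption: daidzein is bought as the bulk soy isoflavone and tert-butyl (2-methylbut-3-en-2-yl) carbonate as a catalogue reagent (otherwise one operation from 2-methylbut-3-en-2-ol and Boc2O).

**Step 1**
Reactants: 1 daidzein (7-hydroxy-3-(4-hydroxyphenyl)-4H-chromen-4-one)
Product: 2 7-[(2-methylbut-3-en-2-yl)oxy]-3-{4-[(2-methylbut-3-en-2-yl)oxy]phenyl}-4H-chromen-4-one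
Conditions: tert-butyl (2-methylbut-3-en-2-yl) carbonate (3 equiv), Pd(PPh3)4 (5 mol%), THF–DMF, 0 °C to rt
Reagents that add atoms: tert-butyl (2-methylbut-3-en-2-yl) carbonate, C=CC(C)(C)OC(=O)OC(C)(C)C
Why: Tsuji–Trost-type O-allylation in which zerovalent palladium ionises the tertiary allylic carbonate (CO2 and tert-butoxide leave, the alkoxide deprotonating the phenol) and each phenoxide attacks the more substituted terminus of the 1,1-dimethylallyl palladium complex at low temperature, giving the tertiary allyl aryl ether at both oxygens; no stereocentre is formed.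

**Step 2**
Reactants: 2 7-[(2-methylbut-3-en-2-yl)oxy]-3-{4-[(2-methylbut-3-en-2-yl)oxy]phenyl}-4H-chromen-4-one
Product: 3 7-hydroxy-3-[4-hydroxy-3-(3-methylbut-2-en-1-yl)phenyl]-8-(3-methylbut-2-en-1-yl)-4H-chromen-4-one (8,3'-diprenyldaidzein)
Conditions: N,N-diethylaniline, 135 °C, argon
Reagents that add atoms: none
Why: Double aromatic Claisen rearrangement ([3,3]-sigmatropic shift with allyl inversion, then re-aromatisation) in which each 1,1-dimethylallyl ether delivers a linear prenyl group to an ortho carbon, on ring B to C3' (its two ortho positions are equivalent) and on ring A to C8, the position favoured in 7-allyloxychromones because the C7–C8 bond has the higher double-bond character, while the weakly basic solvent keeps the new ortho-prenylphenols from acid-induced cyclisation.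

**Step 3**
Reactants: 3 7-hydroxy-3-[4-hydroxy-3-(3-methylbut-2-en-1-yl)phenyl]-8-(3-methylbut-2-en-1-yl)-4H-chromen-4-one
Product: 4 3-[4-hydroxy-3-(3-methylbut-2-en-1-yl)phenyl]-8-(3-methylbut-2-en-1-yl)-7-[(triisopropylsilyl)oxy]-4H-chromen-4-one
Conditions: i-Pr3SiCl (1.05 equiv), K2CO3 (1.0 equiv), DMF, 0 °C to rt
Reagents that add atoms: triisopropylsilyl chloride, CC(C)[Si](Cl)(C(C)C)C(C)C
Why: Acidity-controlled mono-O-silylation, since the 7-OH is a vinylogous carboxylic acid (pKa about 7) and takes the single equivalent of base whereas the 4'-OH (pKa about 10) stays protonated and does not react with the bulky chlorosilane without a nucleophilic catalyst, so only the ring A phenol is capped.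

**Step 4**
Reactants: 4 3-[4-hydroxy-3-(3-methylbut-2-en-1-yl)phenyl]-8-(3-methylbut-2-en-1-yl)-7-[(triisopropylsilyl)oxy]-4H-chromen-4-one
Product: 5 3-(2,2-dimethylchroman-6-yl)-8-(3-methylbut-2-en-1-yl)-7-[(triisopropylsilyl)oxy]-4H-chromen-4-one
Conditions: p-TsOH·H2O (10 mol%), toluene, 60 °C
Reagents that add atoms: none
Why: Biomimetic cycloetherification (acid-catalysed intramolecular Markovnikov hydroalkoxylation, 6-endo) in which the free 4'-OH adds to the tertiary carbon of its ortho prenyl group to close the 2,2-dimethylchroman ring D, while the ring A prenyl group, flanked only by the hindered and weakly basic silyl ether oxygen, has no internal nucleophile and stays open.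

**Step 5**
Reactants: 5 3-(2,2-dimethylchroman-6-yl)-8-(3-methylbut-2-en-1-yl)-7-[(triisopropylsilyl)oxy]-4H-chromen-4-one
Product: 7 (3R,4R)-3-(2,2-dimethylchroman-6-yl)-8-(3-methylbut-2-en-1-yl)-7-[(triisopropylsilyl)oxy]chroman-4-ol (3-aryl and 4-OH cis), via racemic silyl isoflavanone 6 (not isolated)
Conditions: RuCl[(R,R)-TsDPEN](p-cymene) (5 mol%), HCO2H–Et3N (5:2), EtOAc, 40 °C
Reagents that add atoms: none
Why: Noyori–Ikariya asymmetric transfer hydrogenation with dynamic kinetic resolution, in which hydride adds to C2 to give isoflavanone 6, whose C3 centre racemises through the enol under Et3N, and the (R,R)-catalyst reduces the (3R)-ketone selectively to the (4R)-alcohol with hydride delivered anti to the aryl group, so the cis-(3R,4R) product accumulates, the silyl ether preventing para-quinone methide formation and loss of the benzylic oxygen and the isolated prenyl alkene being inert to the metal hydride.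

**Step 6**
Reactants: 7 (3R,4R)-3-(2,2-dimethylchroman-6-yl)-8-(3-methylbut-2-en-1-yl)-7-[(triisopropylsilyl)oxy]chroman-4-ol
Product: 8 (3R)-3-(2,2-dimethylchroman-6-yl)-8-(3-methylbut-2-en-1-yl)-7-[(triisopropylsilyl)oxy]chroman-4-one
Conditions: Dess–Martin periodinane (1.3 equiv), CH2Cl2, 0 °C to rt
Reagents that add atoms: none
Why: Dess–Martin oxidation of the secondary benzylic alcohol under base-free conditions restores the C4 ketone without enolising C3, so the (3R) centre from step 5 is carried over unchanged (its CIP descriptor is the same in alcohol and ketone).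

**Step 7**
Reactants: 8 (3R)-3-(2,2-dimethylchroman-6-yl)-8-(3-methylbut-2-en-1-yl)-7-[(triisopropylsilyl)oxy]chroman-4-one
Product: 9 (3R)-3-(2,2-dimethylchroman-6-yl)-7-hydroxy-8-(3-methylbut-2-en-1-yl)chroman-4-one (CNP0139927.1)
Conditions: KHF2 (2 equiv), MeOH, rt
Reagents that add atoms: none
Why: Fluoride-induced desilylation of the aryl silyl ether, which is activated by the para carbonyl group, in a weakly acidic and base-free medium that neither enolises the configurationally labile α-aryl ketone nor cyclises the ortho-prenylphenol.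

**Compound list**
1 | daidzein, 7-hydroxy-3-(4-hydroxyphenyl)-4H-chromen-4-one | O=c1c(-c2ccc(O)cc2)coc2cc(O)ccc12 | starting material
2 | 7-[(2-methylbut-3-en-2-yl)oxy]-3-{4-[(2-methylbut-3-en-2-yl)oxy]phenyl}-4H-chromen-4-one | C=CC(C)(C)Oc1ccc(cc1)-c1coc2cc(OC(C)(C)C=C)ccc2c1=O | intermediate
3 | 7-hydroxy-3-[4-hydroxy-3-(3-methylbut-2-en-1-yl)phenyl]-8-(3-methylbut-2-en-1-yl)-4H-chromen-4-one | CC(C)=CCc1cc(ccc1O)-c1coc2c(CC=C(C)C)c(O)ccc2c1=O | intermediate
4 | 3-[4-hydroxy-3-(3-methylbut-2-en-1-yl)phenyl]-8-(3-methylbut-2-en-1-yl)-7-[(triisopropylsilyl)oxy]-4H-chromen-4-one | CC(C)=CCc1cc(ccc1O)-c1coc2c(CC=C(C)C)c(O[Si](C(C)C)(C(C)C)C(C)C)ccc2c1=O | intermediate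
5 | 3-(2,2-dimethylchroman-6-yl)-8-(3-methylbut-2-en-1-yl)-7-[(triisopropylsilyl)oxy]-4H-chromen-4-one | CC(C)=CCc1c(O[Si](C(C)C)(C(C)C)C(C)C)ccc2c1occ(-c1ccc3c(c1)CCC(C)(C)O3)c2=O | intermediate
6 | racemic 3-(2,2-dimethylchroman-6-yl)-8-(3-methylbut-2-en-1-yl)-7-[(triisopropylsilyl)oxy]chroman-4-one (not isolated) | CC(C)=CCc1c(O[Si](C(C)C)(C(C)C)C(C)C)ccc2c1OCC(c1ccc3c(c1)CCC(C)(C)O3)C2=O | intermediate
7 | (3R,4R)-3-(2,2-dimethylchroman-6-yl)-8-(3-methylbut-2-en-1-yl)-7-[(triisopropylsilyl)oxy]chroman-4-ol (cis) | CC(C)=CCc1c(O[Si](C(C)C)(C(C)C)C(C)C)ccc2c1OC[C@@H](c1ccc3c(c1)CCC(C)(C)O3)[C@H]2O | intermediate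
8 | (3R)-3-(2,2-dimethylchroman-6-yl)-8-(3-methylbut-2-en-1-yl)-7-[(triisopropylsilyl)oxy]chroman-4-one | CC(C)=CCc1c(O[Si](C(C)C)(C(C)C)C(C)C)ccc2c1OC[C@@H](c1ccc3c(c1)CCC(C)(C)O3)C2=O | intermediate
9 | (3R)-3-(2,2-dimethylchroman-6-yl)-7-hydroxy-8-(3-methylbut-2-en-1-yl)chroman-4-one | CC(C)=CCc1c(O)ccc2c1OC[C@@H](c1ccc3c(c1)CCC(C)(C)O3)C2=O | target

**Total step count:** 7
**Longest linear sequence:** 7 (1 to 9, fully linear)

**Steps most likely to fail**

Step 4 (closing ring D on one of two ortho-prenylphenols). The danger is that the silyl group is lost or its oxygen takes part, so that ring A closes as well. The fallback sets out from 4 and uses an oxidative ring closure that needs a free phenol. DDQ in dioxane at 80 °C converts only the free 4'-hydroxy-3'-prenyl unit, through its ortho-quinone methide and a 6π-electrocyclisation, into 3-(2,2-dimethyl-2H-chromen-6-yl)-8-(3-methylbut-2-en-1-yl)-7-[(triisopropylsilyl)oxy]-4H-chromen-4-one F2. Hydrogen with RhCl(PPh3)3 in benzene–EtOH then saturates only the cis-disubstituted chromene alkene, because the trisubstituted prenyl and chromone alkenes react far more slowly, and the route is rejoined at 5.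

Step 1 (branched O-allylation of two phenols of very different acidity on a poorly soluble substrate). The ether of the acidic 7-OH can re-ionise on palladium and drift to the linear prenyl ether or to C-allylation. The fallback sets out from 1 and builds the tertiary ethers without π-allyl chemistry. Alkylation with 3-chloro-3-methylbut-1-yne (K2CO3, KI, CuI, acetone, reflux) gives 7-[(2-methylbut-3-yn-2-yl)oxy]-3-{4-[(2-methylbut-3-yn-2-yl)oxy]phenyl}-4H-chromen-4-one F1. Semi-hydrogenation of both alkynes (H2, Pd/CaCO3 poisoned with Pb(OAc)2, quinoline, EtOAc) then comes back to the route at 2.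

Step 5 (transfer hydrogenation with dynamic kinetic resolution on the hindered silyl ether). Slow conjugate reduction, partial desilylation followed by over-reduction, or incomplete racemisation of 6 would lower yield or ee. The fallback sets out from 5 and replaces the reduction/re-oxidation pair by an enantioselective protonation. Conjugate reduction with LiBH(s-Bu)3 (THF, −78 °C) and trapping of the enolate with Me3SiCl give 3-(2,2-dimethylchroman-6-yl)-8-(3-methylbut-2-en-1-yl)-7-[(triisopropylsilyl)oxy]-4-[(trimethylsilyl)oxy]-2H-chromene F3. Protonation of this silyl enol ether with phenol, catalysed by a chiral BINOL-derived N-triflyl thiophosphoramide in toluene (catalyst enantiomer chosen to give the 3R ketone), leads directly to 8, so that 7 and step 6 are skipped.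

**Further compounds**
F1 | step 1 | 7-[(2-methylbut-3-yn-2-yl)oxy]-3-{4-[(2-methylbut-3-yn-2-yl)oxy]phenyl}-4H-chromen-4-one | C#CC(C)(C)Oc1ccc(cc1)-c1coc2cc(OC(C)(C)C#C)ccc2c1=O
F2 | step 4 | 3-(2,2-dimethyl-2H-chromen-6-yl)-8-(3-methylbut-2-en-1-yl)-7-[(triisopropylsilyl)oxy]-4H-chromen-4-one | CC(C)=CCc1c(O[Si](C(C)C)(C(C)C)C(C)C)ccc2c1occ(-c1ccc3c(c1)C=CC(C)(C)O3)c2=O
F3 | step 5 | 3-(2,2-dimethylchroman-6-yl)-8-(3-methylbut-2-en-1-yl)-7-[(triisopropylsilyl)oxy]-4-[(trimethylsilyl)oxy]-2H-chromene | CC(C)=CCc1c(O[Si](C(C)C)(C(C)C)C(C)C)ccc2c1OCC(c1ccc3c(c1)CCC(C)(C)O3)=C2O[Si](C)(C)C
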